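**Remark on the chemistry:** flavanone numbering is used for every intermediate (C2–C8a for the 4‑methoxyphenyl half, double primes for the other half). The target is taken as the (2R,3S,2''R,3''R) isomer, 2,3‑trans and 2'',3''‑cis. The bis(dioxinone) precursor and its cyclised product keep these four descriptors, because the priority order at each centre does not change, so their structures need no correction.

## Structural features

Sikokianin B is a 3,3''‑biflavanone: two 5,7‑dihydroxychroman‑4‑one units (rings A/C and A''/C'') joined by a single bond between C3 and C3'', one with a 4‑methoxyphenyl group at C2 and the other with a 4‑hydroxyphenyl group at C2''. The four stereocentres C2, C3, C3'' and C2'' are contiguous: ring C is 2,3‑trans, ring C'' is 2'',3''‑cis, and C3/C3'' have unlike descriptors, so no symmetry operation relates the halves. Read along C4–C3–C3''–C4'', the core is a 2,3‑disubstituted succinyl unit whose substituents are two aryl carbinol carbons, with C2/C3 in an anti‑aldol and C2''/C3'' in a syn‑aldol relationship. C3 and C3'' are α to aryl ketones and β to ring oxygens, so base causes epimerisation and retro‑oxa‑Michael opening, first in the cis half. O1–C2 and O1''–C2'' are 4‑alkoxybenzylic ethers that can ionise in strong acid, and the free phloroglucinol rings are nucleophilic and easily oxidised. The real difficulty is the unsymmetrical stereotetrad and its survival while two identical, unprotected A rings are attached. The key step uses the fact that C5–C8 of each ring A can be read as a tri‑β‑carbonyl chain on C8a of ring C, and that C4a is the nucleophilic α‑carbon of the vinylogous ester O1–C8a=C4a–C4=O of a 2,3‑dihydro‑4‑pyranone. Both A rings can therefore be closed last, at C4a–C5 and C4a''–C5'', from a non‑aromatic core under neutral conditions.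

## Logic of the disconnections

22 ⇒ 21. The O–CH2Ph bond on the phenol of the C2'' aryl group is cut. A free phenol would add to the ketenes of the ring‑forming step, whereas the benzyl ether is inert to every reagent of the route and leaves by neutral hydrogenolysis. The forward step must spare the benzylic C2–O1 and C2''–O1'' bonds and both aryl ketones.

21 ⇒ 19. C4a–C5 and C4a''–C5'' are cut and each aromatic ring is unfolded into a masked tri‑β‑carbonyl arm on C8a. This removes two arenes and four phenols at once, and the stereotetrad is then carried by a core whose C3 and C3'' hydrogens are only weakly acidic. The forward step must acylate C4a and C4a'' selectively, without base and without touching C2''/C3''.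

19 ⇒ 13 + 16 (through 18). O1–C8a and O1''–C8a'' are cut (cyclodehydration of two δ‑hydroxy‑β‑diketones), then C4–C4a and C4''–C4a'' (Claisen condensations). All ten carbons of both arms then come from two molecules of 16 in one operation, and the two acyl carbons of 13, although different in kind, are both acyl donors. The forward step must acylate two hindered carbonyls without enolising them, and close each hydroxyl onto its own C8a under acid mild enough for the 4‑alkoxybenzylic carbinols. Forming both rings C by cycloaddition to a C3–C3''‑linked bis(diene) was set aside: one reaction type would have to give trans in one ring and cis in the other at two almost identical sites.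

16 ⇒ 14. The bond between the acetyl carbon and the former ring methyl (C8a–C8 of the final skeleton) is cut. The gain is a purchasable four‑carbon building block, and the demand is γ‑selective C‑acylation of a dienolate.

13 ⇒ 12. The O–Si bond at C2 is cut. The silyl ether is needed only to stop retro‑aldol cleavage under the base of the next step and must fall off in the acid that closes the rings.

12 ⇒ 9 + 10. C2–C3 is cut as an aldol bond. In 9 the five‑membered lactone O1''–C2''–C3''–C3–C4 makes C3 the only readily enolised carbon, fixes the enolate geometry as E (anti aldol, hence the trans ring C later), and lets the C3'' substituent direct the new bond to the opposite face (the unlike C3/C3'' pair). The forward step must be run under kinetic control, with deprotonation at C3 and not at C3''.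

9 ⇒ 7 (through 8). The amide C4''–N bond is exchanged back to the imide and the lactone O1''–C4 bond is opened to a hydroxy ester. The lactone is chosen because it protects O1'', activates C4 as an acyl donor and cannot be followed by a second lactone (that ring would be trans‑fused). The forward step must exchange the auxiliary without touching the ester and then lactonise without eroding C2''.

7 ⇒ 4 + 5. C2''–C3'' is cut as a syn aldol bond. One auxiliary‑controlled reaction sets both stereocentres of the future cis ring and so fixes the absolute configuration of the whole molecule. The demand is clean formation of the Z enolate next to the imide and not next to the ester.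

4 ⇒ 1 + 2. The N–acyl bond is cut, leaving a commercial succinic half ester and a commercial auxiliary. The only demand is acylation at the free acid terminus.

## Other disconnections considered

Alternative 1: The cut is C2''–C3'' in the cis ring. In the forward sense the diazo ketone A1, whose diazo carbon is the future C3'' and already carries the flavon‑3‑yl group, would lose nitrogen on Rh2(S‑PTTL)4. The carbenoid would insert into a benzylic C–H bond of the ortho 4‑silyloxybenzyl ether and close ring C'' to give the cis flavonyl‑flavanone A2.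
- In favour: both A rings are present from the start as purchased arenes, so no benzannulation is needed; on this point it is the better plan. The cis pair would be set by a chiral catalyst in the ring‑forming event.
- Against: closing a six‑membered ring by insertion competes with attack of the ether oxygen on the carbenoid (oxonium ylide, then 1,2‑shift) and with Wolff rearrangement. In A2 the C3'' hydrogen is flanked by an aryl ketone and a chromone carbon, so the cis pair would be very easily lost. A2 also still lacks C2 and C3: the trans pair and the C3/C3'' relationship would have to come from reduction of a tetrasubstituted chromone double bond next to that labile centre, where hydrogenation would be expected to add cis. Five silyl ethers would then need basic fluoride.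
- Comparison: A2 carries two of the four stereocentres, whereas 19 carries all four before any arene exists. Both key steps close a six‑membered ring through a reactive intermediate without close precedent, so on mechanistic risk they are equal. The alternative needs several operations after its key step against one in the chosen plan.

Alternative 2: The cuts are O1''–C2'' and C3''–C4''. On heating, the phenol A4 would lose water to the o‑quinone methide A5, which would add as a heterodiene across the Z‑styryl double bond of the trans‑3‑styrylflavan A3 to give the pentabenzyl biflavan A6.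
- In favour: inverse‑demand [4+2] additions of o‑quinone methides are well established, and the polarity of both partners matches the required regiochemistry. Suprafacial addition would translate the Z geometry into the cis C2''/C3'' pair. The conditions are neutral and thermal, equal to the chosen key step in mildness, and the plan is the more convergent one because two large halves are joined in the ring‑forming step.
- Against: the face of the alkene relative to C3 is governed only by an allylic stereocentre on a freely rotating bond, so the C3/C3'' relationship is not secured. Z‑styrenes are sluggish partners and can isomerise, and A5 can dimerise. A6 is also at the wrong oxidation level: C4 and C4'' are methylene groups and would have to be oxidised to ketones in the presence of C2–H and C2''–H, which are benzylic and α to oxygen and therefore more reactive, and of five benzyl ethers.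
- Comparison: the alternative builds the skeleton faster, but the chosen plan has both carbonyls in place from the first step and needs no oxidation‑level change. Mechanistically the cycloaddition is better precedented than the ketene closure. In step economy the late double oxidation and the five‑fold deprotection outweigh the convergence.

Alternative 3: The cuts are O1–C2 and O1''–C2''. Under a quinine‑derived thiourea base the two free ortho‑phenols of the bis‑chalcone A7 would add to the β‑carbons of their enones, with protonation at C3 and C3'', to give the pentabenzyl ether A8.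
- In favour: this is the shortest route and the closest to the biosynthetic chalcone‑to‑flavanone closure. A7 is only a few condensations away from commercial materials and both A rings are bought, so on step economy it is the better plan.
- Against: four stereocentres would have to be set in one operation. C3 and C3'' arise by protonation and stay epimerisable under the basic catalyst, and the oxa‑Michael addition is reversible, so the thermodynamically preferred trans,trans arrangement is expected to win over the needed trans/cis one. A single catalyst would have to treat two enones differently although they differ only in a remote methyl versus benzyl ether. Each hydroxyl can also add to either enone only if the crowded, twisted diene allows it.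
- Comparison: structurally the alternative sets all stereochemistry at the end under equilibrating conditions, whereas the chosen plan sets each centre early under separate, kinetically controlled steps and never exposes the cis pair to base afterwards. Mechanistically the oxa‑Michael closure is well known and the ketene closure is not. The chosen plan accepts more steps and a riskier ring closure in exchange for control of the stereotetrad.

Key step: step 8

## Route

Step 1
Reactants: 1 4‑(tert‑butoxy)‑4‑oxobutanoic acid; 2 (R)‑4‑benzyl‑1,3‑oxazolidin‑2‑one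
Product: 4 tert‑butyl 4‑[(4R)‑4‑benzyl‑2‑oxo‑1,3‑oxazolidin‑3‑yl]‑4‑oxobutanoate, via mixed pivalic anhydride 3 (not isolated)
Conditions: tBuCOCl, Et3N, THF, −20 °C; then 2, LiCl, −20 °C → rt
Reagents that add atoms: none
Why: LiCl‑assisted N‑acylation of the oxazolidinone by the mixed anhydride, which is attacked at the unhindered succinyl carbonyl; the tert‑butyl ester is chosen so that the later aldol adduct does not lactonise before the auxiliary is exchanged.

Step 2
Reactants: 4 tert‑butyl 4‑[(4R)‑4‑benzyl‑2‑oxo‑1,3‑oxazolidin‑3‑yl]‑4‑oxobutanoate; 5 4‑(benzyloxy)benzaldehyde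
Product: 7 tert‑butyl (3R)‑3‑[(R)‑[4‑(benzyloxy)phenyl](hydroxy)methyl]‑4‑[(4R)‑4‑benzyl‑2‑oxo‑1,3‑oxazolidin‑3‑yl]‑4‑oxobutanoate, via dibutylboron Z‑enolate 6 (not isolated)
Conditions: nBu2BOTf, iPr2NEt, CH2Cl2, −78 → 0 °C; 5, −78 → 0 °C; pH 7 buffer, MeOH, 30% H2O2, 0 °C
Reagents that add atoms: none
Why: Evans syn aldol; the Z boron enolate, formed only next to the imide, reacts through a Zimmerman–Traxler chair in which the benzyl group of the (R)‑auxiliary shields one face, so C3'' and C2'' should both be formed R (syn), the relationship that later becomes the cis ring C''.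

Step 3
Reactants: 7 tert‑butyl (3R)‑3‑[(R)‑[4‑(benzyloxy)phenyl](hydroxy)methyl]‑4‑[(4R)‑4‑benzyl‑2‑oxo‑1,3‑oxazolidin‑3‑yl]‑4‑oxobutanoate
Product: 9 (2R,3R)‑2‑[4‑(benzyloxy)phenyl]‑N‑methoxy‑N‑methyl‑5‑oxooxolane‑3‑carboxamide, via hydroxy N‑methoxy‑N‑methylamide 8 (not isolated)
Conditions: AlMe3, MeNH(OMe)·HCl, CH2Cl2, −15 → 0 °C; 1 M HCl work‑up; crude in CF3CO2H–CH2Cl2 (1:4), 0 °C → rt
Reagents that add atoms: N,O‑dimethylhydroxylamine hydrochloride, CNOC.Cl
Why: Aluminium amide transamination of a β‑hydroxy imide (the aluminium alkoxide directs attack to the exocyclic carbonyl) gives the amide and returns the auxiliary; acid then removes the tert‑butyl group and the γ‑hydroxy acid lactonises. Even if the benzylic carbinol ionises, closure should return the more stable 2,3‑trans lactone, which is the isomer needed.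

Step 4
Reactants: 9 (2R,3R)‑2‑[4‑(benzyloxy)phenyl]‑N‑methoxy‑N‑methyl‑5‑oxooxolane‑3‑carboxamide; 10 4‑methoxybenzaldehyde
Product: 12 (2R,3R,4S)‑2‑[4‑(benzyloxy)phenyl]‑4‑[(R)‑hydroxy(4‑methoxyphenyl)methyl]‑N‑methoxy‑N‑methyl‑5‑oxooxolane‑3‑carboxamide, via lactone lithium enolate 11 (not isolated)
Conditions: LiN(SiMe3)2 (1.1 equiv), THF, −78 °C; 10, −78 °C, 15 min; AcOH, −78 °C
Reagents that add atoms: none
Why: Aldol addition of a lactone lithium enolate; the base removes the lactone α‑proton, which is more acidic and less hindered than the tertiary amide α‑hydrogen at C3''. The ring fixes the enolate as E, so the closed transition state should give the anti carbinol (C2 R), and the aldehyde approaches opposite to the neighbouring carboxamide, which sets C3 as S, trans to the C3'' substituent. The cold acid quench prevents retro‑aldol equilibration.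

Step 5
Reactants: 12 (2R,3R,4S)‑2‑[4‑(benzyloxy)phenyl]‑4‑[(R)‑hydroxy(4‑methoxyphenyl)methyl]‑N‑methoxy‑N‑methyl‑5‑oxooxolane‑3‑carboxamide
Product: 13 (2R,3R,4S)‑2‑[4‑(benzyloxy)phenyl]‑N‑methoxy‑4‑[(R)‑(4‑methoxyphenyl)(triethylsilyloxy)methyl]‑N‑methyl‑5‑oxooxolane‑3‑carboxamide
Conditions: Et3SiCl, imidazole, DMAP (cat.), DMF, 0 °C → rt
Reagents that add atoms: chlorotriethylsilane, CC[Si](Cl)(CC)CC
Why: Silylation of the secondary benzylic alcohol; the ether blocks retro‑aldol cleavage under the strongly basic conditions of step 7 and is removed by the acid used there.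

Step 6
Reactants: 14 2,2,6‑trimethyl‑4H‑1,3‑dioxin‑4‑one
Product: 16 2,2‑dimethyl‑6‑(2‑oxopropyl)‑4H‑1,3‑dioxin‑4‑one, via dioxinone lithium dienolate 15 (not isolated)
Conditions: LiN(SiMe3)2 (1.0 equiv), THF, −78 °C; AcCl (0.5 equiv), −78 → −40 °C; 1 M HCl
Reagents that add atoms: acetyl chloride, CC(Cl)=O
Why: γ‑Deprotonation of the vinylogous ester gives the dienolate, which is C‑acylated at the γ‑carbon (vinylogous Claisen acylation); two equivalents of dienolate per acyl chloride are used because the product is more acidic than 14.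

Step 7
Reactants: 13 (2R,3R,4S)‑2‑[4‑(benzyloxy)phenyl]‑N‑methoxy‑4‑[(R)‑(4‑methoxyphenyl)(triethylsilyloxy)methyl]‑N‑methyl‑5‑oxooxolane‑3‑carboxamide; 16 2,2‑dimethyl‑6‑(2‑oxopropyl)‑4H‑1,3‑dioxin‑4‑one
Product: 19 bis(dioxinone) precursor (2R,3S,2'R,3'R)‑2'‑[4‑(benzyloxy)phenyl]‑6,6'‑bis[(2,2‑dimethyl‑4‑oxo‑4H‑1,3‑dioxin‑6‑yl)methyl]‑2‑(4‑methoxyphenyl)‑2,2',3,3'‑tetrahydro‑4H,4'H‑[3,3'‑bipyran]‑4,4'‑dione, via keto‑dioxinone dilithium dianion 17 (not isolated), via open‑chain bis(diketo‑dioxinone) 18 (not isolated)
Conditions: 16 (6 equiv), LiN(iPr)2 (12 equiv), THF, −78 → −40 °C; 13, −78 → −20 °C; AcOH; crude, TsOH·H2O (0.2 equiv), THF–H2O (20:1), 0 °C → rt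
Reagents that add atoms: none
Why: Claisen condensation of the terminal carbanion of the dianion with both acyl groups of 13 (lactone opening at C4, substitution of the amide at C4'' through its stable chelate) builds C4–C4a and C4''–C4a'' and frees O1''; aqueous acid then cleaves the silyl ether and each δ‑hydroxy‑β‑diketone cyclodehydrates to the 2,3‑dihydro‑4‑pyranone. Closure of a hydroxyl onto C4 or C4'' of the other half would give a five‑membered enol ether that leaves the second hydroxyl without a partner (the second five‑membered ring would be trans‑fused), and vinylogous esters exchange under aqueous acid, so the bis(pyranone) is the expected thermodynamic product. Acid is used because base would trigger aldol‑type aromatisation of the chains onto C4 and C4'' and could epimerise C3''.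

Step 8
Reactants: 19 bis(dioxinone) precursor (2R,3S,2'R,3'R)‑2'‑[4‑(benzyloxy)phenyl]‑6,6'‑bis[(2,2‑dimethyl‑4‑oxo‑4H‑1,3‑dioxin‑6‑yl)methyl]‑2‑(4‑methoxyphenyl)‑2,2',3,3'‑tetrahydro‑4H,4'H‑[3,3'‑bipyran]‑4,4'‑dione
Product: 21 sikokianin B 4‑benzyl ether (2R,3S,2''R,3''R), via bis(acylketene) 20 (not isolated)
Conditions: PhMe (0.002 M), 110 °C, N2 sweep to remove acetone, 3 h
Reagents that add atoms: none
Why: Proposed new method: each dioxinone should lose acetone by retro‑[4+2] near 110 °C to give the acylketene arm O=C=CH–CO–CH2 on C8a; enolisation of the C8 methylene gives the dienylketene C4a=C8a–C8=C7(OH)–C6=C5=O, whose 6π electrocyclisation (or, equivalently, attack of the nucleophilic vinylogous‑ester carbon C4a on the ketene carbon) forms C4a–C5, and tautomerisation of the cyclohexadienone gives the 5,7‑dihydroxy ring. The closest known reaction types are the thermolysis of 2,2‑dimethyl‑1,3‑dioxin‑4‑ones to acylketenes with aromatisation of the derived poly‑β‑carbonyl chains, and the 6π closure of dienylketenes to phenols; what is new is the α‑carbon of a cyclic vinylogous ester as the terminus. Ring A and ring A'' are each closed as six‑membered carbocycles in a 6π (formally C‑acylation) mode onto C4a and C4a''. No stereocentre is created, and C2, C3, C3'' and C2'' are untouched because the medium is neutral and aprotic. The step needs C‑acylation at C4a in preference to ketene dimerisation, to trapping by water or by the phenols of the first ring formed, and to O‑acylation. The six‑atom array puts C5 within reach of C4a only, every other intramolecular closure would give a four‑ or eight‑membered ring, and the aldol‑type fold is impossible because C4 is already the ring carbonyl; high dilution and removal of acetone suppress the bimolecular paths.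

Step 9
Reactants: 21 sikokianin B 4‑benzyl ether (2R,3S,2''R,3''R)
Product: 22 sikokianin B
Conditions: H2 (1 atm), 10% Pd/C, EtOAc–MeOH, rt
Reagents that add atoms: none
Why: Hydrogenolysis of the aryl benzyl ether; at ambient pressure and temperature the C2–O1 and C2''–O1'' bonds and the aryl ketones are expected to survive, and the neutral medium keeps the cis C2''/C3'' pair intact.

## Compound list

1 | 4‑(tert‑butoxy)‑4‑oxobutanoic acid | CC(C)(C)OC(=O)CCC(=O)O | starting material
2 | (R)‑4‑benzyl‑1,3‑oxazolidin‑2‑one | O=C1N[C@H](Cc2ccccc2)CO1 | starting material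
3 | 4‑(tert‑butoxy)‑4‑oxobutanoic pivalic anhydride (formed and used in step 1) | CC(C)(C)OC(=O)CCC(=O)OC(=O)C(C)(C)C | intermediate
4 | tert‑butyl 4‑[(4R)‑4‑benzyl‑2‑oxo‑1,3‑oxazolidin‑3‑yl]‑4‑oxobutanoate | CC(C)(C)OC(=O)CCC(=O)N1[C@H](Cc2ccccc2)COC1=O | intermediate
5 | 4‑(benzyloxy)benzaldehyde | O=Cc1ccc(OCc2ccccc2)cc1 | starting material
6 | dibutylboron (Z)‑enolate of 4 (formed and used in step 2) | CCCCB(CCCC)O/C(=C\CC(=O)OC(C)(C)C)N1[C@H](Cc2ccccc2)COC1=O | intermediate
7 | tert‑butyl (3R)‑3‑[(R)‑[4‑(benzyloxy)phenyl](hydroxy)methyl]‑4‑[(4R)‑4‑benzyl‑2‑oxo‑1,3‑oxazolidin‑3‑yl]‑4‑oxobutanoate (syn aldol) | CC(C)(C)OC(=O)C[C@H]([C@@H](O)c1ccc(OCc2ccccc2)cc1)C(=O)N1[C@H](Cc2ccccc2)COC1=O | intermediate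
8 | tert‑butyl (3R)‑3‑[(R)‑[4‑(benzyloxy)phenyl](hydroxy)methyl]‑4‑[methoxy(methyl)amino]‑4‑oxobutanoate (formed and used in step 3) | CC(C)(C)OC(=O)C[C@H]([C@@H](O)c1ccc(OCc2ccccc2)cc1)C(=O)N(C)OC | intermediate
9 | (2R,3R)‑2‑[4‑(benzyloxy)phenyl]‑N‑methoxy‑N‑methyl‑5‑oxooxolane‑3‑carboxamide (2,3‑trans lactone) | O=C1C[C@H]([C@@H](O1)c1ccc(OCc2ccccc2)cc1)C(=O)N(C)OC | intermediate
10 | 4‑methoxybenzaldehyde | COc1ccc(C=O)cc1 | starting material
11 | lithium enolate of 9 (formed and used in step 4) | [Li]OC1=C[C@H]([C@@H](O1)c1ccc(OCc2ccccc2)cc1)C(=O)N(C)OC | intermediate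
12 | (2R,3R,4S)‑2‑[4‑(benzyloxy)phenyl]‑4‑[(R)‑hydroxy(4‑methoxyphenyl)methyl]‑N‑methoxy‑N‑methyl‑5‑oxooxolane‑3‑carboxamide | O=C1[C@H]([C@@H](O)c2ccc(OC)cc2)[C@H]([C@@H](O1)c1ccc(OCc2ccccc2)cc1)C(=O)N(C)OC | intermediate
13 | (2R,3R,4S)‑2‑[4‑(benzyloxy)phenyl]‑N‑methoxy‑4‑[(R)‑(4‑methoxyphenyl)(triethylsilyloxy)methyl]‑N‑methyl‑5‑oxooxolane‑3‑carboxamide | O=C1[C@H]([C@@H](O[Si](CC)(CC)CC)c2ccc(OC)cc2)[C@H]([C@@H](O1)c1ccc(OCc2ccccc2)cc1)C(=O)N(C)OC | intermediate
14 | 2,2,6‑trimethyl‑4H‑1,3‑dioxin‑4‑one | CC1=CC(=O)OC(C)(C)O1 | starting material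
15 | lithium dienolate of 14 (formed and used in step 6) | C=C1C=C(O[Li])OC(C)(C)O1 | intermediate
16 | 2,2‑dimethyl‑6‑(2‑oxopropyl)‑4H‑1,3‑dioxin‑4‑one | CC(=O)CC1=CC(=O)OC(C)(C)O1 | intermediate
17 | dilithium dianion of 16 (formed and used in step 7) | C=C(O[Li])C=C1C=C(O[Li])OC(C)(C)O1 | intermediate
18 | (5S,6R)‑6‑[(R)‑[4‑(benzyloxy)phenyl](hydroxy)methyl]‑1,10‑bis(2,2‑dimethyl‑4‑oxo‑4H‑1,3‑dioxin‑6‑yl)‑5‑[(R)‑(4‑methoxyphenyl)(triethylsilyloxy)methyl]decane‑2,4,7,9‑tetrone, drawn as the open keto form (formed and used in step 7) | O=C(CC(=O)CC1=CC(=O)OC(C)(C)O1)[C@H]([C@@H](O[Si](CC)(CC)CC)c2ccc(OC)cc2)[C@H]([C@@H](O)c1ccc(OCc2ccccc2)cc1)C(=O)CC(=O)CC1=CC(=O)OC(C)(C)O1 | intermediate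
19 | (2R,3S,2'R,3'R)‑2'‑[4‑(benzyloxy)phenyl]‑6,6'‑bis[(2,2‑dimethyl‑4‑oxo‑4H‑1,3‑dioxin‑6‑yl)methyl]‑2‑(4‑methoxyphenyl)‑2,2',3,3'‑tetrahydro‑4H,4'H‑[3,3'‑bipyran]‑4,4'‑dione (2,3‑trans, 2',3'‑cis) | COc1ccc([C@@H]2OC(CC3=CC(=O)OC(C)(C)O3)=CC(=O)[C@H]2[C@H]2C(=O)C=C(CC3=CC(=O)OC(C)(C)O3)O[C@H]2c2ccc(OCc3ccccc3)cc2)cc1 | intermediate
20 | bis(acylketene) from 19, each arm CH2–CO–CH=C=O (formed and used in step 8) | COc1ccc([C@@H]2OC(CC(=O)C=C=O)=CC(=O)[C@H]2[C@H]2C(=O)C=C(CC(=O)C=C=O)O[C@H]2c2ccc(OCc3ccccc3)cc2)cc1 | intermediate
21 | sikokianin B 4‑benzyl ether, (2R,3S,2''R,3''R) | COc1ccc([C@@H]2Oc3cc(O)cc(O)c3C(=O)[C@H]2[C@H]2C(=O)c3c(O)cc(O)cc3O[C@H]2c2ccc(OCc3ccccc3)cc2)cc1 | intermediate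
22 | sikokianin B, (2R,3S,2''R,3''R) | COc1ccc([C@@H]2Oc3cc(O)cc(O)c3C(=O)[C@H]2[C@H]2C(=O)c3c(O)cc(O)cc3O[C@H]2c2ccc(O)cc2)cc1 | target

## Step count and least certain steps

Total: 9 steps. Longest linear sequence: 8 steps (1, 2, 3, 4, 5, 7, 8, 9); step 6 is a one‑step side branch.

**Step 8 (key step).**
- Risk: bimolecular consumption of the ketenes (dimerisation, addition of traces of water or of the phenols formed in the first ring) or re‑addition of acetone may outrun ring closure, because C4a is only a moderately nucleophilic carbon and the enol tautomer needed for closure is a minor species.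
- Fallback, known chemistry only, from 19 back to 21: 19 would be heated in toluene with an excess of methanol, which traps both acylketenes as esters and gives the bis(methyl β‑keto ester) dimethyl 4,4'‑[(2R,3S,2'R,3'R)‑2'‑[4‑(benzyloxy)phenyl]‑2‑(4‑methoxyphenyl)‑4,4'‑dioxo‑2,2',3,3'‑tetrahydro‑4H,4'H‑[3,3'‑bipyran]‑6,6'‑diyl]bis(3‑oxobutanoate) F1. Mg(OMe)2 in MeOH at 0 °C → rt would then effect the Claisen (Dieckmann‑type) cyclisation of each poly‑β‑keto ester chain: the dienolate formed at the C8 methylene attacks the ester through C4a, methoxide is lost and enolisation gives the phloroglucinol ring. Magnesium chelation keeps the medium only weakly basic, but the cis C2''/C3'' pair is more exposed here than in the thermal step.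

**Step 7.**
- Risk: the dianion may enolise the lactone at C3 rather than add to two hindered, α‑branched acyl carbons, which leaves the acylation incomplete. A diketo‑dioxinone chain may undergo aldol‑type aromatisation onto C4 or C4'' before the pyranone has closed. The 4‑alkoxybenzylic carbinols may ionise in acid, which costs the cis relationship or causes dehydration.
- Fallback, from 13 back to 19: HC≡CMgBr (excess, THF, −78 → 0 °C) would add to the amide and open the lactone to give the bis(ynone) (4S,5R)‑5‑[(R)‑[4‑(benzyloxy)phenyl](hydroxy)methyl]‑4‑[(R)‑(4‑methoxyphenyl)(triethylsilyloxy)methyl]octa‑1,7‑diyne‑3,6‑dione F2. Fluoride buffered with acetic acid would remove the silyl ether, and AgOTf (catalytic, CH2Cl2) would close both δ‑hydroxy ynones in the 6‑endo‑dig mode, the only oxa‑Michael mode open to each hydroxyl, to give (2R,3S,2'R,3'R)‑2'‑[4‑(benzyloxy)phenyl]‑2‑(4‑methoxyphenyl)‑2,2',3,3'‑tetrahydro‑4H,4'H‑[3,3'‑bipyran]‑4,4'‑dione F3. The arms would be attached by vinylogous Mukaiyama–Michael addition of 2,2‑dimethyl‑6‑methylene‑4‑(trimethylsilyloxy)‑4H‑1,3‑dioxine F4 (from 14, LiN(iPr)2, Me3SiCl) to C6 and C6' under tBuMe2SiOTf in CH2Cl2 at −78 °C, giving the bis(silyl enol ether) adduct F5 (arms drawn trans to the aryl groups). Saegusa–Ito oxidation with palladium diacetate, Pd(OAc)2, in MeCN would restore both C5=C6 double bonds and return the route to 19. The two new acetal‑type centres of F5 are destroyed again, so their configuration does not matter.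

**Step 4.**
- Risk: poor selection between the two faces of the aldehyde, because lithium lactone enolates discriminate only moderately between closed and open transition states with aromatic aldehydes. Retro‑aldol equilibration on warming would erode C2 further.
- Fallback, from 9 back to 12: the enolate 11 would be C‑acylated with 4‑methoxybenzoyl chloride (two equivalents of base) to the β‑keto lactone (2R,3R,4S)‑2‑[4‑(benzyloxy)phenyl]‑N‑methoxy‑4‑(4‑methoxybenzoyl)‑N‑methyl‑5‑oxooxolane‑3‑carboxamide F6. Its C3 is epimerisable and should settle trans to the carboxamide. The ketone would then be reduced under non‑chelating, Felkin–Anh‑type control (K[HB(sBu)3], or PhMe2SiH with fluoride), which is expected to favour the anti carbinol 12; Zn(BH4)2 would be the chelation‑controlled counterpart if the sense proves opposite. Any unwanted C2 epimer from the aldol can be oxidised with Dess–Martin periodinane to the same F6 and recycled.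

**Step 3.**
- Risk: the aluminium amide may attack the ring carbonyl of the auxiliary or the tert‑butyl ester, or the adduct may lactonise early and lose the hydroxyl that directs the exchange.
- Fallback, from 7 back to 9: LiOH/H2O2 (THF–H2O, 0 °C) would cleave the auxiliary to (2R)‑2‑[(R)‑[4‑(benzyloxy)phenyl](hydroxy)methyl]‑4‑(tert‑butoxy)‑4‑oxobutanoic acid F7. CF3CO2H would lactonise it to (2R,3R)‑2‑[4‑(benzyloxy)phenyl]‑5‑oxooxolane‑3‑carboxylic acid F8, and amide coupling with MeNH(OMe)·HCl (carbodiimide/HOBt, iPr2NEt, CH2Cl2) would give 9.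

## Further compounds

F1 | step 8 | dimethyl 4,4'‑[(2R,3S,2'R,3'R)‑2'‑[4‑(benzyloxy)phenyl]‑2‑(4‑methoxyphenyl)‑4,4'‑dioxo‑2,2',3,3'‑tetrahydro‑4H,4'H‑[3,3'‑bipyran]‑6,6'‑diyl]bis(3‑oxobutanoate) | COc1ccc([C@@H]2OC(CC(=O)CC(=O)OC)=CC(=O)[C@H]2[C@H]2C(=O)C=C(CC(=O)CC(=O)OC)O[C@H]2c2ccc(OCc3ccccc3)cc2)cc1
F2 | step 7 | (4S,5R)‑5‑[(R)‑[4‑(benzyloxy)phenyl](hydroxy)methyl]‑4‑[(R)‑(4‑methoxyphenyl)(triethylsilyloxy)methyl]octa‑1,7‑diyne‑3,6‑dione | C#CC(=O)[C@H]([C@@H](O[Si](CC)(CC)CC)c1ccc(OC)cc1)[C@H]([C@@H](O)c1ccc(OCc2ccccc2)cc1)C(=O)C#C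
F3 | step 7 | (2R,3S,2'R,3'R)‑2'‑[4‑(benzyloxy)phenyl]‑2‑(4‑methoxyphenyl)‑2,2',3,3'‑tetrahydro‑4H,4'H‑[3,3'‑bipyran]‑4,4'‑dione | COc1ccc([C@@H]2OC=CC(=O)[C@H]2[C@H]2C(=O)C=CO[C@H]2c2ccc(OCc3ccccc3)cc2)cc1
F4 | step 7 | 2,2‑dimethyl‑6‑methylene‑4‑(trimethylsilyloxy)‑4H‑1,3‑dioxine | C=C1C=C(O[Si](C)(C)C)OC(C)(C)O1
F5 | step 7 | 3,3'‑linked bis[4‑(tert‑butyldimethylsilyloxy)‑3,6‑dihydro‑2H‑pyran] adduct carrying the (2,2‑dimethyl‑4‑oxo‑4H‑1,3‑dioxin‑6‑yl)methyl arms at C6 and C6', trans to the C2 and C2' aryl groups | COc1ccc([C@@H]2O[C@@H](CC3=CC(=O)OC(C)(C)O3)C=C(O[Si](C)(C)C(C)(C)C)[C@H]2[C@H]2C(O[Si](C)(C)C(C)(C)C)=C[C@H](CC3=CC(=O)OC(C)(C)O3)O[C@H]2c2ccc(OCc3ccccc3)cc2)cc1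
F6 | step 4 | (2R,3R,4S)‑2‑[4‑(benzyloxy)phenyl]‑N‑methoxy‑4‑(4‑methoxybenzoyl)‑N‑methyl‑5‑oxooxolane‑3‑carboxamide | O=C1[C@H](C(=O)c2ccc(OC)cc2)[C@H]([C@@H](O1)c1ccc(OCc2ccccc2)cc1)C(=O)N(C)OC
F7 | step 3 | (2R)‑2‑[(R)‑[4‑(benzyloxy)phenyl](hydroxy)methyl]‑4‑(tert‑butoxy)‑4‑oxobutanoic acid | CC(C)(C)OC(=O)C[C@H]([C@@H](O)c1ccc(OCc2ccccc2)cc1)C(=O)O
F8 | step 3 | (2R,3R)‑2‑[4‑(benzyloxy)phenyl]‑5‑oxooxolane‑3‑carboxylic acid | O=C1C[C@H]([C@@H](O1)c1ccc(OCc2ccccc2)cc1)C(=O)O
A1 | alternative 1 | diazo ketone: 2‑diazo‑2‑(pentasilylated flavon‑3‑yl)‑1‑aryl ethanone with an ortho 4‑(tert‑butyldimethylsilyloxy)benzyl ether | COc1ccc(-c2oc3cc(O[Si](C)(C)C(C)(C)C)cc(O[Si](C)(C)C(C)(C)C)c3c(=O)c2C(=[N+]=[N-])C(=O)c2c(O[Si](C)(C)C(C)(C)C)cc(O[Si](C)(C)C(C)(C)C)cc2OCc2ccc(O[Si](C)(C)C(C)(C)C)cc2)cc1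
A2 | alternative 1 | cis‑3‑(flavon‑3‑yl)flavanone pentakis(tert‑butyldimethylsilyl) ether | COc1ccc(-c2oc3cc(O[Si](C)(C)C(C)(C)C)cc(O[Si](C)(C)C(C)(C)C)c3c(=O)c2[C@H]2C(=O)c3c(O[Si](C)(C)C(C)(C)C)cc(O[Si](C)(C)C(C)(C)C)cc3O[C@H]2c2ccc(O[Si](C)(C)C(C)(C)C)cc2)cc1
A3 | alternative 2 | trans‑5,7‑bis(benzyloxy)‑3‑[(Z)‑2‑[4‑(benzyloxy)phenyl]ethenyl]‑2‑(4‑methoxyphenyl)chromane | COc1ccc([C@@H]2Oc3cc(OCc4ccccc4)cc(OCc4ccccc4)c3C[C@H]2/C=C\c2ccc(OCc3ccccc3)cc2)cc1
A4 | alternative 2 | 3,5‑bis(benzyloxy)‑2‑(hydroxymethyl)phenol | OCc1c(O)cc(OCc2ccccc2)cc1OCc1ccccc1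
A5 | alternative 2 | 3,5‑bis(benzyloxy)‑6‑methylidenecyclohexa‑2,4‑dien‑1‑one (o‑quinone methide) | C=C1C(=O)C=C(OCc2ccccc2)C=C1OCc1ccccc1
A6 | alternative 2 | pentabenzyl 3,3''‑biflavan with CH2 at C4 and C4'' | COc1ccc([C@@H]2Oc3cc(OCc4ccccc4)cc(OCc4ccccc4)c3C[C@H]2[C@H]2Cc3c(OCc4ccccc4)cc(OCc4ccccc4)cc3O[C@H]2c2ccc(OCc3ccccc3)cc2)cc1
A7 | alternative 3 | (E,E)‑bis‑chalcone: 2,3‑bis[2,4‑bis(benzyloxy)‑6‑hydroxybenzoyl]‑1‑[4‑(benzyloxy)phenyl]‑4‑(4‑methoxyphenyl)buta‑1,3‑diene | COc1ccc(/C=C(/C(=O)c2c(O)cc(OCc3ccccc3)cc2OCc2ccccc2)C(=C/c2ccc(OCc3ccccc3)cc2)\C(=O)c2c(O)cc(OCc3ccccc3)cc2OCc2ccccc2)cc1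
A8 | alternative 3 | sikokianin B pentabenzyl ether | COc1ccc([C@@H]2Oc3cc(OCc4ccccc4)cc(OCc4ccccc4)c3C(=O)[C@H]2[C@H]2C(=O)c3c(OCc4ccccc4)cc(OCc4ccccc4)cc3O[C@H]2c2ccc(OCc3ccccc3)cc2)cc1
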